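Retrosynthetic overview
- Target 18 (1S,2R, trans) comes from the trans C2-ester/C3-formyl 1,2-dihydronaphthalene 15 by reduction, allylic oxidation and debenzylation; 15 comes from the C2 gem-diester enal 13 by loss of one ester and equilibration at C2.
- Ring B is cut at C4a–C4 and C2–C3: the four-atom unit C4a–C8a–C1–C2 of 7 (aryl bromide carbon to malonate carbon) is bridged by buta-1,3-diene, three of whose carbons become C4, C3 and the formyl carbon; the fourth is later cleaved off.
- C1 is set before ring closure by rhodium-catalysed asymmetric aryl addition to the arylidene malonate 5; the C4a bromide comes from 4-bromo-2,6-dimethoxyphenol.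
- Ring order: ring A and the pendant guaiacyl ring are bought; ring B is the only ring formed (step 5). The C3 epimers converge in step 7 and C2 is fixed in step 8.

Key step: step 5

Remark on numbering: core atoms are C1 (aryl-bearing), C2 (hydroxymethyl-bearing), C3 (formyl-bearing), C4, and ring A = C4a–C8a with OMe on C6 and C8 and OH on C7; compounds 9–11 are mixtures of C3 epimers by design.
Assumption: which antipode of the chiral diene delivers the aryl group to the Re face of C1 of 5 is to be fixed in a test reaction; both antipodes are available.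

Step 1
Reactants: 1 4-bromo-2,6-dimethoxyphenol
Product: 2 2-(benzyloxy)-5-bromo-1,3-dimethoxybenzene
Conditions: BnBr (1.2 equiv), K2CO3 (2 equiv), DMF, 60 °C
Reagents that add atoms: benzyl bromide, BrCc1ccccc1
Why: Williamson ether synthesis on the phenoxide protects the future C7 hydroxyl as a benzyl ether that should survive every later step and is removed by BCl3 at the end.

Step 2
Reactants: 2 2-(benzyloxy)-5-bromo-1,3-dimethoxybenzene
Product: 3 3-(benzyloxy)-6-bromo-2,4-dimethoxybenzaldehyde
Conditions: Cl2CHOMe (1.5 equiv), TiCl4 (2 equiv), CH2Cl2, −78 → 0 °C; then H2O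
Reagents that add atoms: dichloromethyl methyl ether, COC(Cl)Cl; water, O
Why: Rieche formylation: the two free ring positions of 2 are equivalent, each ortho to one methoxy group and para to the other, so the formyl group can only enter between OMe and Br, and the low temperature is chosen to spare the benzyl ether.

Step 3
Reactants: 3 3-(benzyloxy)-6-bromo-2,4-dimethoxybenzaldehyde; 4 dimethyl malonate
Product: 5 dimethyl 2-{[3-(benzyloxy)-6-bromo-2,4-dimethoxyphenyl]methylidene}propanedioate
Conditions: piperidine (0.2 equiv), AcOH (0.2 equiv), toluene, reflux, Dean–Stark trap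
Reagents that add atoms: none
Why: Knoevenagel condensation driven by azeotropic removal of water; the two identical esters leave no E/Z question.

Step 4
Reactants: 5 dimethyl 2-{[3-(benzyloxy)-6-bromo-2,4-dimethoxyphenyl]methylidene}propanedioate; 6 [4-(benzyloxy)-3-methoxyphenyl]boronic acid
Product: 7 dimethyl 2-{(S)-[3-(benzyloxy)-6-bromo-2,4-dimethoxyphenyl][4-(benzyloxy)-3-methoxyphenyl]methyl}propanedioate
Conditions: [RhCl(C2H4)2]2 (2.5 mol %), chiral diene Ph-bod* (2,5-diphenylbicyclo[2.2.2]octa-2,5-diene, 5.5 mol %, antipode giving Re-face arylation), KOH (0.2 equiv), 6 (2 equiv), 1,4-dioxane/H2O 10:1, 50 °C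
Reagents that add atoms: none
Why: Hayashi–Miyaura asymmetric 1,4-addition: the aryl group passes from boron to monovalent rhodium, the aryl–rhodium species inserts the doubly activated alkene and water protonates the rhodium enolate; the chiral diene directs the aryl group to the Re face of C1, which sets the (S) centre, and the aryl bromide is not expected to react with monovalent rhodium under these conditions.

Step 5
Reactants: 7 dimethyl 2-{(S)-[3-(benzyloxy)-6-bromo-2,4-dimethoxyphenyl][4-(benzyloxy)-3-methoxyphenyl]methyl}propanedioate; 8 buta-1,3-diene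
Product: 9 dimethyl (1S)-7-(benzyloxy)-1-[4-(benzyloxy)-3-methoxyphenyl]-3-ethenyl-6,8-dimethoxy-3,4-dihydronaphthalene-2,2(1H)-dicarboxylate (both C3 epimers)
Conditions: Pd(OAc)2 (10 mol %), PPh3 (20 mol %), K2CO3 (2.5 equiv), n-Bu4NCl (1 equiv), 8 (10 equiv), DMF, 100 °C, sealed tube
Reagents that add atoms: none
Why: Pd(OAc)2 is reduced in situ by PPh3 to zerovalent palladium, which inserts into the C4a–Br bond of 7; the arylpalladium bromide (divalent palladium) adds across one double bond of 8 with the aryl group going to the terminal carbon (C4a–C4 bond), and the carbonate-generated malonate anion attacks the resulting π-allyl complex at its near terminus (C2–C3 bond), setting zerovalent palladium free again. The closest known reaction type is the Larock carboannulation of 1,3-dienes by o-halobenzyl malonates, which gives 3-vinyltetralin-2,2-dicarboxylates; here the benzylic carbon carries an extra aryl group and the halide is a bromide. Ring B is closed by 6-exo attack of the tethered soft carbon nucleophile on the proximal allyl carbon, which is favoured over attack at the distal terminus (8-membered ring). The new stereocentre C3 is not controlled, both epimers are expected and both are carried on because C3 becomes sp2 in step 7; C1 has no acidic hydrogen under carbonate and should keep its configuration. The step needs site selectivity between the two aryl rings, which the single C–Br bond on ring A secures, and it needs diene insertion and allyl capture to outrun C–H palladation of the neighbouring aryl ring and β-hydride loss, which the large excess of diene and the intramolecular malonate anion are meant to secure.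

Step 6
Reactants: 9 dimethyl (1S)-7-(benzyloxy)-1-[4-(benzyloxy)-3-methoxyphenyl]-3-ethenyl-6,8-dimethoxy-3,4-dihydronaphthalene-2,2(1H)-dicarboxylate
Product: 11 dimethyl (1S)-7-(benzyloxy)-1-[4-(benzyloxy)-3-methoxyphenyl]-3-formyl-6,8-dimethoxy-3,4-dihydronaphthalene-2,2(1H)-dicarboxylate (both C3 epimers), via vicinal diol 10 (not isolated)
Conditions: OsO4 (2 mol %), NaIO4 (4 equiv), 2,6-lutidine (2 equiv), 1,4-dioxane/H2O 3:1, 23 °C
Reagents that add atoms: sodium periodate, [Na+].[O-]I(=O)(=O)=O; osmium tetroxide, O=[Os](=O)(=O)=O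
Why: Lemieux–Johnson cleavage: OsO4 dihydroxylates the only alkene and NaIO4 cleaves the diol to the C3 aldehyde while re-oxidising osmium, with 2,6-lutidine as buffer; the electron-rich arenes and benzyl ethers are not attacked.

Step 7
Reactants: 11 dimethyl (1S)-7-(benzyloxy)-1-[4-(benzyloxy)-3-methoxyphenyl]-3-formyl-6,8-dimethoxy-3,4-dihydronaphthalene-2,2(1H)-dicarboxylate
Product: 13 dimethyl (1S)-7-(benzyloxy)-1-[4-(benzyloxy)-3-methoxyphenyl]-3-formyl-6,8-dimethoxynaphthalene-2,2(1H)-dicarboxylate, via trimethylsilyl enol ether 12 (not isolated)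
Conditions: TMSOTf (1.3 equiv), Et3N (2 equiv), CH2Cl2, 0 °C; then Pd(OAc)2 (10 mol %), O2 (1 atm), DMSO, 40 °C
Reagents that add atoms: none
Why: Saegusa–Ito oxidation in its aerobic catalytic form: divalent palladium takes the enol silane to a C3-bound palladium enolate, and because C2 is still quaternary the β-hydride can only come from the benzylic C4, so the C3=C4 enal forms regiospecifically and both C3 epimers converge.

Step 8
Reactants: 13 dimethyl (1S)-7-(benzyloxy)-1-[4-(benzyloxy)-3-methoxyphenyl]-3-formyl-6,8-dimethoxynaphthalene-2,2(1H)-dicarboxylate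
Product: 15 methyl (1S,2R)-7-(benzyloxy)-1-[4-(benzyloxy)-3-methoxyphenyl]-3-formyl-6,8-dimethoxy-1,2-dihydronaphthalene-2-carboxylate (1,2-trans), via C2-epimeric monoester 14 (not isolated)
Conditions: LiCl (3 equiv), H2O (2 equiv), DMSO, 140 °C, argon; then DBU (0.2 equiv), CH2Cl2, 23 °C
Reagents that add atoms: none
Why: Krapcho dealkoxycarbonylation: chloride removes one ester methyl by SN2 attack, the half-carboxylate loses CO2 and the ester enolate is protonated at C2 (kinetically anti to the aryl group, giving mainly cis), and DBU then equilibrates the epimerisable C2 centre to the trans isomer, in which the C1 aryl and C2 ester are both pseudoaxial and so avoid the C8 methoxy and the C3 formyl group.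

Step 9
Reactants: 15 methyl (1S,2R)-7-(benzyloxy)-1-[4-(benzyloxy)-3-methoxyphenyl]-3-formyl-6,8-dimethoxy-1,2-dihydronaphthalene-2-carboxylate
Product: 16 [(1S,2R)-7-(benzyloxy)-1-[4-(benzyloxy)-3-methoxyphenyl]-6,8-dimethoxy-1,2-dihydronaphthalene-2,3-diyl]dimethanol
Conditions: i-Bu2AlH (5 equiv), CH2Cl2, −78 → 0 °C; then aq. KNaC4H4O6
Reagents that add atoms: none
Why: i-Bu2AlH reduces the ester and, by 1,2-addition, the enal to the diol without touching the trisubstituted alkene or the benzyl ethers; after this step C2 is no longer enolisable.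

Step 10
Reactants: 16 [(1S,2R)-7-(benzyloxy)-1-[4-(benzyloxy)-3-methoxyphenyl]-6,8-dimethoxy-1,2-dihydronaphthalene-2,3-diyl]dimethanol
Product: 17 (1S,2R)-7-(benzyloxy)-1-[4-(benzyloxy)-3-methoxyphenyl]-2-(hydroxymethyl)-6,8-dimethoxy-1,2-dihydronaphthalene-3-carbaldehyde
Conditions: activated MnO2 (15 equiv), CH2Cl2, 23 °C
Reagents that add atoms: none
Why: Chemoselective allylic oxidation: MnO2 oxidises the cinnamyl-type carbinol on C3 and leaves the saturated primary alcohol on C2, and the conjugated hydroxy-aldehyde should stay open-chain so that over-oxidation through a lactol is slow.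

Step 11
Reactants: 17 (1S,2R)-7-(benzyloxy)-1-[4-(benzyloxy)-3-methoxyphenyl]-2-(hydroxymethyl)-6,8-dimethoxy-1,2-dihydronaphthalene-3-carbaldehyde
Product: 18 (1S,2R)-7-hydroxy-1-(4-hydroxy-3-methoxyphenyl)-2-(hydroxymethyl)-6,8-dimethoxy-1,2-dihydronaphthalene-3-carbaldehyde
Conditions: BCl3 (5 equiv), C6HMe5 (6 equiv), CH2Cl2, −78 °C; then H2O, 0 °C
Reagents that add atoms: none
Why: Lewis-acid debenzylation: BCl3 cleaves both aryl benzyl ethers at low temperature and pentamethylbenzene traps the benzyl cation by Friedel–Crafts alkylation, so the electron-rich rings, the methyl ethers and the enal should stay intact, where hydrogenolysis would reduce the alkene.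

Compound list
1 | 4-bromo-2,6-dimethoxyphenol | COc1cc(Br)cc(OC)c1O | starting material
2 | 2-(benzyloxy)-5-bromo-1,3-dimethoxybenzene | COc1cc(Br)cc(OC)c1OCc1ccccc1 | intermediate
3 | 3-(benzyloxy)-6-bromo-2,4-dimethoxybenzaldehyde | COc1cc(Br)c(C=O)c(OC)c1OCc1ccccc1 | intermediate
4 | dimethyl malonate | COC(=O)CC(=O)OC | starting material
5 | dimethyl 2-{[3-(benzyloxy)-6-bromo-2,4-dimethoxyphenyl]methylidene}propanedioate | COC(=O)C(=Cc1c(Br)cc(OC)c(OCc2ccccc2)c1OC)C(=O)OC | intermediate
6 | [4-(benzyloxy)-3-methoxyphenyl]boronic acid | COc1cc(B(O)O)ccc1OCc1ccccc1 | starting material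
7 | dimethyl 2-{(S)-[3-(benzyloxy)-6-bromo-2,4-dimethoxyphenyl][4-(benzyloxy)-3-methoxyphenyl]methyl}propanedioate | COc1cc([C@H](C(C(=O)OC)C(=O)OC)c2c(Br)cc(OC)c(OCc3ccccc3)c2OC)ccc1OCc1ccccc1 | intermediate
8 | buta-1,3-diene | C=CC=C | starting material
9 | dimethyl (1S)-7-(benzyloxy)-1-[4-(benzyloxy)-3-methoxyphenyl]-3-ethenyl-6,8-dimethoxy-3,4-dihydronaphthalene-2,2(1H)-dicarboxylate (C3 epimers) | COc1cc([C@H]2c3c(cc(OC)c(OCc4ccccc4)c3OC)CC(C=C)C2(C(=O)OC)C(=O)OC)ccc1OCc1ccccc1 | intermediate
10 | dimethyl (1S)-7-(benzyloxy)-1-[4-(benzyloxy)-3-methoxyphenyl]-3-(1,2-dihydroxyethyl)-6,8-dimethoxy-3,4-dihydronaphthalene-2,2(1H)-dicarboxylate (diastereomer mixture) | COc1cc([C@H]2c3c(cc(OC)c(OCc4ccccc4)c3OC)CC(C(O)CO)C2(C(=O)OC)C(=O)OC)ccc1OCc1ccccc1 | intermediate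
11 | dimethyl (1S)-7-(benzyloxy)-1-[4-(benzyloxy)-3-methoxyphenyl]-3-formyl-6,8-dimethoxy-3,4-dihydronaphthalene-2,2(1H)-dicarboxylate (C3 epimers) | COc1cc([C@H]2c3c(cc(OC)c(OCc4ccccc4)c3OC)CC(C=O)C2(C(=O)OC)C(=O)OC)ccc1OCc1ccccc1 | intermediate
12 | dimethyl (1S)-7-(benzyloxy)-1-[4-(benzyloxy)-3-methoxyphenyl]-6,8-dimethoxy-3-{[(trimethylsilyl)oxy]methylidene}-3,4-dihydronaphthalene-2,2(1H)-dicarboxylate (E/Z mixture) | COc1cc([C@H]2c3c(cc(OC)c(OCc4ccccc4)c3OC)CC(=CO[Si](C)(C)C)C2(C(=O)OC)C(=O)OC)ccc1OCc1ccccc1 | intermediate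
13 | dimethyl (1S)-7-(benzyloxy)-1-[4-(benzyloxy)-3-methoxyphenyl]-3-formyl-6,8-dimethoxynaphthalene-2,2(1H)-dicarboxylate | COc1cc([C@H]2c3c(cc(OC)c(OCc4ccccc4)c3OC)C=C(C=O)C2(C(=O)OC)C(=O)OC)ccc1OCc1ccccc1 | intermediate
14 | methyl (1S)-7-(benzyloxy)-1-[4-(benzyloxy)-3-methoxyphenyl]-3-formyl-6,8-dimethoxy-1,2-dihydronaphthalene-2-carboxylate (C2 epimers) | COc1cc([C@H]2c3c(cc(OC)c(OCc4ccccc4)c3OC)C=C(C=O)C2C(=O)OC)ccc1OCc1ccccc1 | intermediate
15 | methyl (1S,2R)-7-(benzyloxy)-1-[4-(benzyloxy)-3-methoxyphenyl]-3-formyl-6,8-dimethoxy-1,2-dihydronaphthalene-2-carboxylate | COc1cc([C@H]2c3c(cc(OC)c(OCc4ccccc4)c3OC)C=C(C=O)[C@@H]2C(=O)OC)ccc1OCc1ccccc1 | intermediate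
16 | [(1S,2R)-7-(benzyloxy)-1-[4-(benzyloxy)-3-methoxyphenyl]-6,8-dimethoxy-1,2-dihydronaphthalene-2,3-diyl]dimethanol | COc1cc([C@H]2c3c(cc(OC)c(OCc4ccccc4)c3OC)C=C(CO)[C@@H]2CO)ccc1OCc1ccccc1 | intermediate
17 | (1S,2R)-7-(benzyloxy)-1-[4-(benzyloxy)-3-methoxyphenyl]-2-(hydroxymethyl)-6,8-dimethoxy-1,2-dihydronaphthalene-3-carbaldehyde | COc1cc([C@H]2c3c(cc(OC)c(OCc4ccccc4)c3OC)C=C(C=O)[C@@H]2CO)ccc1OCc1ccccc1 | intermediate
18 | (1S,2R)-7-hydroxy-1-(4-hydroxy-3-methoxyphenyl)-2-(hydroxymethyl)-6,8-dimethoxy-1,2-dihydronaphthalene-3-carbaldehyde, i.e. (3R,4S)-6-hydroxy-4-(4-hydroxy-3-methoxyphenyl)-3-(hydroxymethyl)-5,7-dimethoxy-3,4-dihydronaphthalene-2-carbaldehyde | COc1cc([C@H]2c3c(cc(OC)c(O)c3OC)C=C(C=O)[C@@H]2CO)ccc1O | target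

Total step count: 11. Longest linear sequence: 11 steps (1 → 18); the route is fully linear, and 4, 6 and 8 are bought.

Steps most likely to fail

1. Step 5. The arylpalladium bromide may be diverted into C–H palladation of the neighbouring guaiacyl ring (fluorene formation), or the π-allyl complex may lose a β-hydrogen to an aryldiene before the hindered malonate carbon attacks. The fallback makes the two bonds one at a time. It sets out from 7: Stille coupling with allyltributylstannane (Pd(PPh3)4, toluene, 110 °C) should give the allylarene dimethyl 2-{(S)-[3-(benzyloxy)-2,4-dimethoxy-6-(prop-2-en-1-yl)phenyl][4-(benzyloxy)-3-methoxyphenyl]methyl}propanedioate F1. Cross-metathesis with (Z)-but-2-ene-1,4-diyl diacetate (RuCl2(H2IMes)(PCy3)(=CHPh), the second-generation Grubbs catalyst, CH2Cl2, 40 °C) should then give the (E)-allylic acetate F2. NaH followed by Pd(PPh3)4 in THF at 65 °C ionises the acetate to the same π-allyl complex, and the malonate closes ring B by intramolecular Tsuji–Trost alkylation. The fallback comes back to the route at 9.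

2. Step 4. Insertion of the alkene into the aryl–rhodium bond may be slow because the aryl group on C1 of 5 carries two ortho substituents, so that protodeboronation of 6 takes over and facial selectivity suffers. The fallback gives up catalytic asymmetric induction for resolution. It sets out from 5: CuI-catalysed conjugate addition of [4-(benzyloxy)-3-methoxyphenyl]magnesium bromide F3 (from commercial 1-(benzyloxy)-4-bromo-2-methoxybenzene and Mg, THF) at −20 °C should give the racemic malonate F4. Preparative chromatography on a chiral stationary phase (supercritical CO2/MeOH) separates the (S)-enantiomer from the (R)-enantiomer F5. The fallback comes back to the route at 7.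

3. Step 8. At 140 °C in chloride/DMSO the conjugated aldehyde may degrade, or the C3=C4 bond may migrate into conjugation with the ester, which would make C1–H acidic and put its configuration at risk. The fallback removes the ester by a different mechanism at lower temperature. It sets out from 13: Me3SnOH (1,2-dichloroethane, 80 °C; aq. HCl work-up) cleaves one methyl ester by acyl–oxygen attack to the malonic half-acid F6, which should lose CO2 in toluene at 90 °C (cat. Et3N). The fallback comes back to the route at 14, before the DBU equilibration to 15.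

Further compounds
F1 | step 5 | dimethyl 2-{(S)-[3-(benzyloxy)-2,4-dimethoxy-6-(prop-2-en-1-yl)phenyl][4-(benzyloxy)-3-methoxyphenyl]methyl}propanedioate | COc1cc([C@H](C(C(=O)OC)C(=O)OC)c2c(CC=C)cc(OC)c(OCc3ccccc3)c2OC)ccc1OCc1ccccc1
F2 | step 5 | dimethyl 2-{(S)-[6-[(2E)-4-acetoxybut-2-en-1-yl]-3-(benzyloxy)-2,4-dimethoxyphenyl][4-(benzyloxy)-3-methoxyphenyl]methyl}propanedioate | COc1cc([C@H](C(C(=O)OC)C(=O)OC)c2c(C/C=C/COC(C)=O)cc(OC)c(OCc3ccccc3)c2OC)ccc1OCc1ccccc1
F3 | step 4 | [4-(benzyloxy)-3-methoxyphenyl]magnesium bromide | COc1cc([Mg]Br)ccc1OCc1ccccc1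
F4 | step 4 | racemic dimethyl 2-{[3-(benzyloxy)-6-bromo-2,4-dimethoxyphenyl][4-(benzyloxy)-3-methoxyphenyl]methyl}propanedioate | COc1cc(C(C(C(=O)OC)C(=O)OC)c2c(Br)cc(OC)c(OCc3ccccc3)c2OC)ccc1OCc1ccccc1
F5 | step 4 | dimethyl 2-{(R)-[3-(benzyloxy)-6-bromo-2,4-dimethoxyphenyl][4-(benzyloxy)-3-methoxyphenyl]methyl}propanedioate | COc1cc([C@@H](C(C(=O)OC)C(=O)OC)c2c(Br)cc(OC)c(OCc3ccccc3)c2OC)ccc1OCc1ccccc1
F6 | step 8 | (1S)-7-(benzyloxy)-1-[4-(benzyloxy)-3-methoxyphenyl]-3-formyl-6,8-dimethoxy-2-(methoxycarbonyl)-1,2-dihydronaphthalene-2-carboxylic acid (C2 epimers) | COc1cc([C@H]2c3c(cc(OC)c(OCc4ccccc4)c3OC)C=C(C=O)C2(C(=O)O)C(=O)OC)ccc1OCc1ccccc1
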